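**Plan**

- Ring atoms: C1 carries two prenyl groups, C2 is a ketone, C3 carries the isobutyryl group, C4 is the enol C–OH, C5 is the carbinol carbon (OH and prenyl), and C6 is the ketone between C5 and C1. The side chains on C1 (two) and C5 (one) all end in the same CH=C(CH3)2 unit, so each is traced back to an allyl group and all three are finished in one cross-metathesis.
- The retrosynthesis cuts, in order: the three side-chain C=C bonds, the benzoate ester on the C5 oxygen, the C5–allyl bond, the C5–O bond, the two C1–allyl bonds and the C3–acyl bond, which leads back to phloroglucinol.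
- Forward, the only ring is the carbocycle of phloroglucinol and is never built. It is acylated at C3, dearomatised by double allylation at C1, oxygenated at C5 as a benzoate, allylated at C5 and debenzoylated, and the three prenyl termini are installed together at the end.
- The single stereocentre, C5 (S), is set in the palladium-catalysed asymmetric allylation of the prochiral C5-benzoyloxy enolate under a chiral diphosphine. It is quaternary, and no later step breaks a bond to it.

Key step: step 6

Assumption: enolised polyketones are drawn as one tautomer. The sense of induction of the Trost ligand on this enolate cannot be predicted with confidence, so the ligand enantiomer that delivers the S benzoate would be assigned from the first run.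

**Step 1**
Reactants: 1 phloroglucinol; 2 isobutyryl chloride
Product: 3 2-methyl-1-(2,4,6-trihydroxyphenyl)propan-1-one
Conditions: AlCl3 (4 equiv), PhNO2, 0 °C to 65 °C; then ice/1 M HCl
Reagents that add atoms: none
Why: Friedel–Crafts acylation of a very electron-rich, threefold-symmetric arene can give only one regioisomer, and the first acyl group, chelated to aluminium, deactivates the ring towards a second acylation.

**Step 2**
Reactants: 3 2-methyl-1-(2,4,6-trihydroxyphenyl)propan-1-one; 4 allyl bromide
Product: 6 3,5-dihydroxy-2-(2-methylpropanoyl)-6,6-di(prop-2-en-1-yl)cyclohexa-2,4-dien-1-one, via monoallyl phenol 5 (not isolated)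
Conditions: NaOMe (3 equiv), allyl bromide (2.1 equiv), MeOH, 0 °C to rt; 1 M HCl; pH-controlled extraction, then SiO2
Reagents that add atoms: allyl bromide (second equivalent of 4), C=CCBr
Why: Alkylative dearomatisation by twofold C-alkylation of the ambident phloroglucinolate in a protic solvent: after the first allyl group enters a free ring carbon, the compact allyl bromide can alkylate that same, now more electron-rich carbon a second time, and the resulting non-aromatic vinylogous acid should be separable from the aromatic 3,5-diallyl isomer through its stronger acidity.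

**Step 3**
Reactants: 6 3,5-dihydroxy-2-(2-methylpropanoyl)-6,6-di(prop-2-en-1-yl)cyclohexa-2,4-dien-1-one
Product: 7 2,6-dihydroxy-5-(2-methylpropanoyl)-4-oxo-3,3-di(prop-2-en-1-yl)cyclohexa-1,5-dien-1-yl benzoate
Conditions: NaH (2.1 equiv), THF–DMF, 0 °C; (PhCO2)2 (1.0 equiv), 0 °C to rt; 1 M HCl
Reagents that add atoms: dibenzoyl peroxide, O=C(OOC(=O)c1ccccc1)c1ccccc1
Why: Electrophilic α-benzoyloxylation of a β-dicarbonyl enolate: C5, the only unsubstituted nucleophilic ring carbon, attacks the O–O bond with loss of benzoate, and re-enolisation of the product makes its anion a poorer nucleophile, so one equivalent of peroxide should stop at the monobenzoate.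

**Step 4**
Reactants: 7 2,6-dihydroxy-5-(2-methylpropanoyl)-4-oxo-3,3-di(prop-2-en-1-yl)cyclohexa-1,5-dien-1-yl benzoate; 8 allyl tert-butyl carbonate
Product: 9 (1S)-2-hydroxy-3-(2-methylpropanoyl)-4,6-dioxo-1,5,5-tri(prop-2-en-1-yl)cyclohex-2-en-1-yl benzoate
Conditions: Pd2(dba)3·CHCl3 (2.5 mol %), DACH-phenyl Trost ligand (6 mol %, as the enantiomer that leads to the S benzoate 9), 8 (1.2 equiv), CH2Cl2, 0 °C to rt
Reagents that add atoms: none
Why: Tsuji–Trost asymmetric allylic alkylation: the carbonate ionises on zerovalent palladium to a π-allyl complex and tert-butoxide, which deprotonates the acidic dione without attacking the enol benzoate, and the soft prochiral enolate attacks the allyl terminus through C5 on the face left open by the chiral ligand pocket, setting C5 as S, while O-allyl by-products re-ionise and C3 stays locked in the conjugated triketone.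

**Step 5**
Reactants: 9 (1S)-2-hydroxy-3-(2-methylpropanoyl)-4,6-dioxo-1,5,5-tri(prop-2-en-1-yl)cyclohex-2-en-1-yl benzoate
Product: 10 (4S)-3,4-dihydroxy-2-(2-methylpropanoyl)-4,6,6-tri(prop-2-en-1-yl)cyclohex-2-ene-1,5-dione
Conditions: K2CO3 (2.5 equiv), MeOH, 0 °C, short reaction time; cold 1 M HCl to pH 3
Reagents that add atoms: none
Why: Base-mediated transesterification of a tertiary benzoate activated by two flanking carbonyl groups; the ring is shielded as its triketonate anion, the low temperature and immediate acidic quench should hold back α-ketol ring contraction, and C5 keeps its configuration because no bond to it is broken.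

**Step 6**
Reactants: 10 (4S)-3,4-dihydroxy-2-(2-methylpropanoyl)-4,6,6-tri(prop-2-en-1-yl)cyclohex-2-ene-1,5-dione; 11 2-methylbut-2-ene
Product: 12 (4S)-3,4-dihydroxy-4,6,6-tris(3-methylbut-2-en-1-yl)-2-(2-methylpropanoyl)cyclohex-2-ene-1,5-dione
Conditions: second-generation Hoveyda–Grubbs catalyst (2 × 5 mol %), 2-methylbut-2-ene as solvent (large excess; minimum CH2Cl2 to dissolve), Ar, sealed vessel, 25 °C
Reagents that add atoms: 2-methylbut-2-ene (two further equivalents of 11, one olefin being consumed per allyl group), CC=C(C)C
Why: The ruthenium carbene, which in this medium rests mainly as the isopropylidene and ethylidene species formed from 2-methylbut-2-ene, adds to each terminal allyl alkene in a [2+2] cycloaddition, and cycloreversion of the ruthenacyclobutane releases the CH2 terminus (ultimately as propene, three equivalents in all) and leaves the CH=C(CH3)2 end on the substrate (Chauvin mechanism). The closest known reaction type is the allyl-to-prenyl cross-metathesis with this olefin that is routinely applied to C-allylated acylphloroglucinol and related polyketide cores. No ring closes and no stereocentre is formed; C5 is a fully substituted bystander and cannot epimerise. The selectivity needed is cross-metathesis over ring-closing metathesis of the two allyl groups on C1, which would give a spiro cyclopentene: using the partner olefin as solvent keeps the share of substrate-bound carbene small and traps it bimolecularly, and working at room temperature rather than at reflux favours that bimolecular trap over the unimolecular closure. After the first exchange on C1 the pair is allyl/prenyl, whose closure would have to engage a trisubstituted alkene and is slow, and every prenyl alkene formed is itself a poor substrate, so the material should converge on the triprenyl product (crotyl-terminated intermediates re-enter the cycle). The free enol and tertiary alcohol are compatible with ruthenium carbenes and need no protection.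

**Compound list**

1 | phloroglucinol (benzene-1,3,5-triol) | Oc1cc(O)cc(O)c1 | starting material
2 | isobutyryl chloride (2-methylpropanoyl chloride) | CC(C)C(Cl)=O | starting material
3 | 2-methyl-1-(2,4,6-trihydroxyphenyl)propan-1-one | CC(C)C(=O)c1c(O)cc(O)cc1O | intermediate
4 | allyl bromide (3-bromoprop-1-ene) | C=CCBr | starting material
5 | monoallyl phenol, 2-methyl-1-[2,4,6-trihydroxy-3-(prop-2-en-1-yl)phenyl]propan-1-one (not isolated) | CC(C)C(=O)c1c(O)cc(O)c(CC=C)c1O | intermediate
6 | 3,5-dihydroxy-2-(2-methylpropanoyl)-6,6-di(prop-2-en-1-yl)cyclohexa-2,4-dien-1-one | C=CCC1(CC=C)C(=O)C(C(=O)C(C)C)=C(O)C=C1O | intermediate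
7 | 2,6-dihydroxy-5-(2-methylpropanoyl)-4-oxo-3,3-di(prop-2-en-1-yl)cyclohexa-1,5-dien-1-yl benzoate (C5 benzoate of 6) | C=CCC1(CC=C)C(=O)C(C(=O)C(C)C)=C(O)C(OC(=O)c2ccccc2)=C1O | intermediate
8 | allyl tert-butyl carbonate (tert-butyl prop-2-en-1-yl carbonate) | C=CCOC(=O)OC(C)(C)C | starting material
9 | (1S)-2-hydroxy-3-(2-methylpropanoyl)-4,6-dioxo-1,5,5-tri(prop-2-en-1-yl)cyclohex-2-en-1-yl benzoate | C=CCC1(CC=C)C(=O)C(C(=O)C(C)C)=C(O)[C@@](OC(=O)c2ccccc2)(CC=C)C1=O | intermediate
10 | (4S)-3,4-dihydroxy-2-(2-methylpropanoyl)-4,6,6-tri(prop-2-en-1-yl)cyclohex-2-ene-1,5-dione (triallyl carbinol) | C=CCC1(CC=C)C(=O)C(C(=O)C(C)C)=C(O)[C@@](O)(CC=C)C1=O | intermediate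
11 | 2-methylbut-2-ene | CC=C(C)C | starting material
12 | (4S)-3,4-dihydroxy-4,6,6-tris(3-methylbut-2-en-1-yl)-2-(2-methylpropanoyl)cyclohex-2-ene-1,5-dione | CC(C)=CCC1(CC=C(C)C)C(=O)C(C(=O)C(C)C)=C(O)[C@@](O)(CC=C(C)C)C1=O | target

Total step count: 6. Longest linear sequence: 6 steps (1 to 12).

**Steps most likely to fail**

Step 4. The enolate is flat and heavily delocalised, and its two flanks (C4 and C6) may look too similar to the ligand pocket, so facial discrimination could be poor; allyl transfer to oxygen could also persist. The fallback sets out from benzoate 7. Allylation with carbonate 8 under Pd(PPh3)4 without a chiral ligand should give the racemic triallyl benzoate F1, a neutral, UV-active compound. Its enantiomers would be separated by preparative chromatography on a chiral stationary phase, and the S enantiomer is 9, where the route is rejoined.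

Step 6. Ring closure of the geminal allyl pair on C1 may outrun the bimolecular exchange, or the exchange may stall at partly converted (crotyl-terminated) stages. The fallback sets out from ketone 3 and introduces the prenyl groups by alkylation instead of metathesis. Threefold C-prenylation with 1-bromo-3-methylbut-2-ene and NaOMe in MeOH, the alkylation pattern typical of acylphloroglucinols, would pass through the 3-prenyl phenol F2 and the 3,5-diprenyl phenol F3 to the 4,6,6-triprenyl dienol F4, in which C5 is still enolic. Hydroxylation of the sodium enolate of F4 at C5 with an enantiopure (camphorsulfonyl)oxaziridine, the enantiomer being selected for the S carbinol, should give 12 directly, with chiral-phase chromatography as a polish if needed. The trisubstituted alkenes are not attacked by this oxidant. The route is rejoined at 12.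

Step 2. The second allyl group may enter the other free ring carbon, which rearomatises to the 3,5-diallyl phenol, or a third allyl group may follow. The fallback blocks that carbon and sets out from acid chloride 2. Friedel–Crafts acylation of commercial methyl 2,4,6-trihydroxybenzoate with 2 (AlCl3) would give the keto ester F5, which has a single free ring carbon. NaOMe and allyl bromide 4 can then lead only through the monoallyl ester F6 to the gem-diallyl ester F7. Heating F7 with aqueous NaOH and acidifying should hydrolyse the vinylogous β-keto ester, and the acid loses CO2 to give 6, where the route is rejoined.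

**Further compounds**

F1 | step 4 | racemic 2-hydroxy-3-(2-methylpropanoyl)-4,6-dioxo-1,5,5-tri(prop-2-en-1-yl)cyclohex-2-en-1-yl benzoate | C=CCC1(CC=C)C(=O)C(C(=O)C(C)C)=C(O)C(OC(=O)c2ccccc2)(CC=C)C1=O
F2 | step 6 | 2-methyl-1-[2,4,6-trihydroxy-3-(3-methylbut-2-en-1-yl)phenyl]propan-1-one | CC(C)C(=O)c1c(O)cc(O)c(CC=C(C)C)c1O
F3 | step 6 | 2-methyl-1-[2,4,6-trihydroxy-3,5-bis(3-methylbut-2-en-1-yl)phenyl]propan-1-one | CC(C)C(=O)c1c(O)c(CC=C(C)C)c(O)c(CC=C(C)C)c1O
F4 | step 6 | 3,5-dihydroxy-4,6,6-tris(3-methylbut-2-en-1-yl)-2-(2-methylpropanoyl)cyclohexa-2,4-dien-1-one | CC(C)=CCC1(CC=C(C)C)C(=O)C(C(=O)C(C)C)=C(O)C(CC=C(C)C)=C1O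
F5 | step 2 | methyl 2,4,6-trihydroxy-3-(2-methylpropanoyl)benzoate | COC(=O)c1c(O)cc(O)c(C(=O)C(C)C)c1O
F6 | step 2 | methyl 2,4,6-trihydroxy-3-(2-methylpropanoyl)-5-(prop-2-en-1-yl)benzoate | COC(=O)c1c(O)c(CC=C)c(O)c(C(=O)C(C)C)c1O
F7 | step 2 | methyl 2,6-dihydroxy-5-(2-methylpropanoyl)-4-oxo-3,3-di(prop-2-en-1-yl)cyclohexa-1,5-diene-1-carboxylate | C=CCC1(CC=C)C(=O)C(C(=O)C(C)C)=C(O)C(C(=O)OC)=C1O
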